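**Remark on the chemistry:** the target has no stereocentre, no stereogenic axis and no configured double bond (the prenyl alkene carries two identical methyl groups). The requirement for a single stereoisomer is therefore met by the one achiral compound, and no step needs stereocontrol.

## Analysis of the target

Target 22 is a diaryl ether with two benzene rings and no further ring. Ring A is a methyl benzoate with C1 (CO2Me), C2 (OH), C3 (H), C4 (CH3), C5 (H) and C6 (O-aryl). Ring B carries the ether oxygen at C1′, CH2OH at C2′, OMe at C4′ and a prenyl ether at C6′. The ether oxygen is ortho-substituted on both sides in both rings (ester and H on ring A, CH2OH and O-prenyl on ring B). Ring B is electron-rich and ring A is activated only by one ester, so direct aryl–oxygen coupling is hindered and poorly activated. The sensitive groups are: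
- the aryl prenyl ether (acid, hydrogenolysis, electrophilic oxidants, Claisen rearrangement on strong heating);
- the electron-rich benzylic alcohol (ionisation under acid);
- the salicylate (saponification, or lactonisation onto the benzylic hydroxyl under base).

The strategy rests on the contiguous C1(CO2Me)–C2(O)–C3(H)–C4(CH3) segment of ring A. It has the substitution pattern of C3–C6 of a 3-carbomethoxy-4-oxy-6-methyl-2-pyrone. Ring A can therefore be grown onto an alkyne that already carries the ring-B oxygen at the future C6, and the hindered Ar–O–Ar bond never has to be made between two finished arenes.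

## Retrosynthetic reasoning

**22 to 20.** The free C2 phenol and the C2′ benzylic alcohol are masked as an aryl acetate and a tert-butyldimethylsilyl ether. Going back, this gives first 21 (phenol free, silyl ether kept) and then 20 (acetate and silyl ether). Both groups come off under mild base and buffered fluoride, which the prenyl ether and the methyl ester tolerate. The acetate is also the group that keeps the pyrone electron-poor in the ring-forming step, so it serves two purposes.

**20 to 12 and 18.** Ring A is cut at C1–C6 and C4–C5. C1–C4, with ester, acetoxy and methyl group in place, is the diene of pyrone 18 (methyl 4-acetoxy-6-methyl-2-oxo-2H-pyran-3-carboxylate). C5 and C6 are the two carbons of aryl ethynyl ether 12. The cut is made here and not at the Ar–O bond because the forward reaction then forms two C–C bonds at unhindered sp carbons. The forward step must add 12 across C3 and C6 of 18 with the aryloxy carbon next to the ester, and then expel the O1–C2 lactone bridge so that the arene forms without an oxidant.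

**12 to 7 and 8.** The alkynyl C–O bond is traced to phenol 7 and trichloroethylene 8 through the (E)-1,2-dichlorovinyl ether 9. The only C–O bond to the hindered ring-B oxygen is thus made by a phenoxide adding to a small linear electrophile. Two equivalents of alkyllithium then convert 9 into the alkyne.

**7 to 5.** The silyl ether and the benzylic alcohol go back through diol 6 to salicylaldehyde 5. The aldehyde is kept as long as possible because it controls the regiochemistry of the preceding etherification.

**5 to 3 and 4.** The prenyl ether is cut to catechol aldehyde 3 and prenyl bromide 4. In the dianion of 3 the oxygen ortho to the formyl group is a stabilised, weakly nucleophilic vinylogous carboxylate, so alkylation should take place on the other oxygen. This differentiates the two catechol oxygens without a protecting group.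

**3 to 1.** The C3 oxygen of 3 is traced through bromide 2 to commercial 2-hydroxy-5-methoxybenzaldehyde 1. Bromination ortho to the phenol followed by copper-mediated hydrolysis installs it.

**18 to 13 and 14.** The acetate is removed to give hydroxypyrone 17. Its C3–C4 bond and its O1–C2 lactone bond are cut to dimethyl malonate 13 and the acetoacetyl unit that dioxinone 14 releases as acetylketene 15, by way of tricarbonyl compound 16.

## Alternatives that were turned down

**Alternative 1:** Ring B is built instead of ring A, by cutting C1′–C2′ and C3′–C4′. Ring A would be carried as a benzodioxinone bearing an oxygen-linked diene, 5-{[4,4-dimethoxy-2-(trimethylsilyloxy)buta-1,3-dien-1-yl]oxy}-2,2,7-trimethyl-4H-1,3-benzodioxin-4-one A2. The dienophile would be tert-butyldimethyl{[(2E)-3-nitroprop-2-en-1-yl]oxy}silane A3. Cycloaddition, then elimination of the nitro group and of one methoxy group, would give 5-{2-[(tert-butyldimethylsilyloxy)methyl]-6-hydroxy-4-methoxyphenoxy}-2,2,7-trimethyl-4H-1,3-benzodioxin-4-one A1.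
- For it: the nitro group gives dependable regiocontrol and leaves without a trace. The prenyl group is put on last, so it never meets an organolithium or prolonged heating. On that point this plan is stronger than the chosen one.
- Against it: A2 is a diene with four heteroatom substituents that needs several steps from a ring-A phenol and hydrolyses easily. Its reacting terminus carries the bulky aryloxy group. Two eliminations are needed for aromatisation, and they compete with hydrolysis of the silyl enol ether to a cyclohexenone. After A1, three further steps remain (prenylation, opening of the dioxinone to the methyl ester, desilylation).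
- Comparison: the chosen route builds both partners from a simple salicylaldehyde and a malonate, aromatises by irreversible loss of a gas, and needs two steps after the key step.

**Alternative 2:** Both the C6–O bond and the C1–carboxyl bond of ring A are cut. The three components are the phenoxide of 2-(1,3-dioxolan-2-yl)-4-methoxy-6-(3-methylbut-2-enyloxy)phenol A5, the aryne from 3-(methoxymethoxy)-5-methyl-2-(trimethylsilyl)phenyl trifluoromethanesulfonate A6, and carbon dioxide A7. Fluoride would release the aryne, the phenoxide would add at the carbon remote from the alkoxy group, and the aryl anion at C1 would be carboxylated. The product would be 2-[2-(1,3-dioxolan-2-yl)-4-methoxy-6-(3-methylbut-2-enyloxy)phenoxy]-6-(methoxymethoxy)-4-methylbenzoic acid A4.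
- For it: this is the most convergent plan, it needs no ynol ether, and the regiochemistry of addition to a 3-alkoxyaryne is at least as secure as the polarity argument of the chosen route.
- Against it: the C1 anion sits between two oxygen substituents and must capture A7 faster than any proton. Protonation gives a decarboxylated diaryl ether that cannot be repaired. A di-ortho-substituted phenoxide is a weak aryne trap and is reversibly carbonated by A7. A6 needs about four steps from a simple resorcinol-type precursor. After A4 come esterification, removal of the methoxymethyl group, acetal hydrolysis and reduction, two of them acidic in the presence of the prenyl ether.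
- Comparison: in the chosen route the ester is part of the pyrone from the start, no anion has to be trapped, and two mild steps follow the key step.

**Alternative 3:** Ring A is cut at C1–C2 and C5–C6. The dienophile is methyl 3-{2-[(tert-butyldimethylsilyloxy)methyl]-4-methoxy-6-(3-methylbut-2-enyloxy)phenoxy}prop-2-ynoate A10, which would come from C-acylation of 11. The diene is [(1-methoxy-3-methylbuta-1,3-dien-1-yl)oxy]trimethylsilane A9. Cycloaddition, loss of the methoxy group and desilylation on acidic work-up would give methyl 2-{2-[(tert-butyldimethylsilyloxy)methyl]-4-methoxy-6-(3-methylbut-2-enyloxy)phenoxy}-6-hydroxy-4-methylbenzoate A8, which is the same structure as 21.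
- For it: it reaches 21 without an acetate to remove, so it is one step shorter after the ring formation. A9 is one step from a simple senecioate ester. A10 should be easier to handle than the terminal ynol ether 12. On step count and handling it is at least as good as the chosen plan.
- Against it: A10 is a push–pull alkyne. The aryloxy donor lowers the electrophilicity of the very carbon that the nucleophilic terminus of A9 must attack, and that carbon is also the hindered one. A stepwise conjugate addition can expel the ring-B aryloxide by addition–elimination, which would break the ether link the route is meant to keep. A9 is also prone to silyl transfer and to attack through its α-carbon.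
- Comparison: the chosen route puts the donor on one component and both acceptors on the other, so polarity and frontier-orbital demand reinforce each other and no leaving group sits at the attacked carbon. The price is one extra, mild deacetylation.

Key step: step 10

## Route

Step 1
Reactants: 1 2-hydroxy-5-methoxybenzaldehyde
Product: 2 3-bromo-2-hydroxy-5-methoxybenzaldehyde
Conditions: Br2, NaOAc, AcOH, rt
Reagents that add atoms: bromine, BrBr
Why: Electrophilic aromatic bromination; the phenol is the strongest director and its para position is blocked by the methoxy group, so the bromine should enter at C3, ortho to the hydroxyl, and the acetate buffer keeps the aldehyde and ether intact.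

Step 2
Reactants: 2 3-bromo-2-hydroxy-5-methoxybenzaldehyde
Product: 3 2,3-dihydroxy-5-methoxybenzaldehyde
Conditions: Cu powder (cat.), aq NaOH, reflux, N2; then HCl
Reagents that add atoms: sodium hydroxide, [Na+].[OH-]
Why: Copper-mediated (Ullmann-type) hydrolysis of an ortho-bromophenol, the classical way to turn a bromosalicylaldehyde or bromovanillin into the catechol; the phenoxide deactivates the aldehyde towards Cannizzaro reaction and exclusion of air protects the catecholate.

Step 3
Reactants: 3 2,3-dihydroxy-5-methoxybenzaldehyde; 4 1-bromo-3-methylbut-2-ene (prenyl bromide)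
Product: 5 2-hydroxy-5-methoxy-3-(3-methylbut-2-enyloxy)benzaldehyde
Conditions: NaH (2.2 equiv), DMSO, rt; then 4 (1.0 equiv), rt; aq HCl work-up
Reagents that add atoms: none
Why: Williamson etherification of the dianion; the 2-oxide is a vinylogous carboxylate conjugated with the formyl group and is the weaker nucleophile, so one equivalent of 4 should alkylate the 3-oxide, as is established for 2,3-dihydroxybenzaldehyde.

Step 4
Reactants: 5 2-hydroxy-5-methoxy-3-(3-methylbut-2-enyloxy)benzaldehyde
Product: 6 2-(hydroxymethyl)-4-methoxy-6-(3-methylbut-2-enyloxy)phenol
Conditions: NaBH4, MeOH/THF, 0 °C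
Reagents that add atoms: none
Why: Borohydride reduction of an aryl aldehyde; the prenyl ether is inert, and the electron-rich salicyl alcohol is worked up cold and neutral and used at once so that it does not ionise to a quinone methide.

Step 5
Reactants: 6 2-(hydroxymethyl)-4-methoxy-6-(3-methylbut-2-enyloxy)phenol
Product: 7 2-[(tert-butyldimethylsilyloxy)methyl]-4-methoxy-6-(3-methylbut-2-enyloxy)phenol
Conditions: TBSCl (1.05 equiv), imidazole, CH2Cl2, 0 °C
Reagents that add atoms: tert-butyldimethylsilyl chloride, CC(C)(C)[Si](C)(C)Cl
Why: Chemoselective silylation of the primary benzylic hydroxyl in the presence of a hydrogen-bonded, doubly ortho-substituted phenol, as known for salicyl alcohols; any aryl silyl ether that forms is cleaved back by brief K2CO3/MeOH.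

Step 6
Reactants: 7 2-[(tert-butyldimethylsilyloxy)methyl]-4-methoxy-6-(3-methylbut-2-enyloxy)phenol; 8 trichloroethylene
Product: 9 tert-butyl{[2-{[(E)-1,2-dichloroethenyl]oxy}-5-methoxy-3-(3-methylbut-2-enyloxy)phenyl]methoxy}dimethylsilane
Conditions: K2CO3, DMF, 70 °C
Reagents that add atoms: none
Why: Known preparation of aryl 1,2-dichlorovinyl ethers: base eliminates HCl from 8 to dichloroacetylene, which the phenoxide adds to in anti fashion to give the (E)-ether; the electrophile is small and linear, so the hindered phenoxide should still react.

Step 7
Reactants: 9 tert-butyl{[2-{[(E)-1,2-dichloroethenyl]oxy}-5-methoxy-3-(3-methylbut-2-enyloxy)phenyl]methoxy}dimethylsilane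
Product: 12 tert-butyl{[2-(ethynyloxy)-5-methoxy-3-(3-methylbut-2-enyloxy)phenyl]methoxy}dimethylsilane, via chloroethynyl ether 10 (not isolated), via lithium alkynyl ether 11 (not isolated)
Conditions: n-BuLi (2.3 equiv), Et2O, −78 → −40 °C; MeOH, −78 °C; NaHCO3 work-up
Reagents that add atoms: none
Why: Established ynol ether synthesis from dichlorovinyl ethers: the first equivalent of n-BuLi dehydrochlorinates 9 to 10, the second exchanges chlorine for lithium to give 11, and a cold protic quench delivers the terminal alkyne; at −78 °C the silyl ether, the prenyl ether and the ring positions should not be metalated.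

Step 8
Reactants: 13 dimethyl malonate; 14 2,2,6-trimethyl-4H-1,3-dioxin-4-one
Product: 17 methyl 4-hydroxy-6-methyl-2-oxo-2H-pyran-3-carboxylate, via acetylketene 15 (not isolated), via dimethyl 2-(3-oxobutanoyl)malonate 16 (not isolated)
Conditions: NaH, THF, 0 °C; 14, PhMe, 110 °C; then aq HCl
Reagents that add atoms: none
Why: Thermal retro-[4+2] of 14 releases 15, which C-acylates the malonate anion (acetoacetylation, as with diketene); the enol oxygen of the methyl ketone in 16 then lactonises onto one ester to give the stabilised 4-hydroxy-2-pyrone.

Step 9
Reactants: 17 methyl 4-hydroxy-6-methyl-2-oxo-2H-pyran-3-carboxylate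
Product: 18 methyl 4-acetoxy-6-methyl-2-oxo-2H-pyran-3-carboxylate
Conditions: Ac2O, pyridine, CH2Cl2, 0 °C; non-aqueous work-up
Reagents that add atoms: acetic anhydride, CC(=O)OC(C)=O
Why: O-Acylation of the acidic 4-hydroxyl of a 4-hydroxy-2-pyrone; C3 is blocked, so no C-acylation or acyl migration can follow, and the activated enol acetate is kept dry and used directly.

Step 10
Reactants: 12 tert-butyl{[2-(ethynyloxy)-5-methoxy-3-(3-methylbut-2-enyloxy)phenyl]methoxy}dimethylsilane; 18 methyl 4-acetoxy-6-methyl-2-oxo-2H-pyran-3-carboxylate
Product: 20 methyl 2-acetoxy-6-{2-[(tert-butyldimethylsilyloxy)methyl]-4-methoxy-6-(3-methylbut-2-enyloxy)phenoxy}-4-methylbenzoate, via bicyclic lactone adduct 19 (not isolated)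
Conditions: 18 (2 equiv), BHT (cat.), PhMe, 110 °C, sealed tube
Reagents that add atoms: none
Why: Proposed new method: the closest known reaction type is the inverse-electron-demand Diels–Alder addition of ketene acetals, enol ethers and ynamines to 3-carbomethoxy-2-pyrones followed by loss of carbon dioxide, which has not been shown for a 4-acyloxy-6-methyl pyrone or for an aryl ethynyl ether. The HOMO of 12 has its large coefficient on the terminal CH and the LUMO of 18 on C6, the δ-carbon of the doubly acceptor-substituted dienyl lactone, so the asynchronous [4+2] transition state leads with the CH–C6 bond and closes the aryloxy carbon onto C3, the carbon stabilised by the lactone and ester carbonyls. This intermolecular suprafacial [4+2] closes the six-membered carbocycle as the 2-oxabicyclo[2.2.2]octadienone 19, and retro-[4+2] loss of the O1–C2 bridge as carbon dioxide should be fast at the reaction temperature because it forms the benzene ring of 20. The two bridgehead stereocentres of 19 form as a racemate and vanish on aromatisation, so no stereocontrol is required. The selectivity needed is regiochemical (aryloxy next to the ester, not next to the methyl group), and it is secured by this polarity match, since the 4-acetoxy group donates towards C3 and C5 and leaves C6 as the electrophilic terminus. The acetate, unlike a free or alkylated 4-oxygen, keeps the diene electron-poor, and 12 cannot fragment to a ketene because its oxygen substituent is an aryl group with no transferable β-hydrogen. A temperature of 110 °C stays well below that of the aromatic Claisen rearrangement of the prenyl ether.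

Step 11
Reactants: 20 methyl 2-acetoxy-6-{2-[(tert-butyldimethylsilyloxy)methyl]-4-methoxy-6-(3-methylbut-2-enyloxy)phenoxy}-4-methylbenzoate
Product: 21 methyl 2-{2-[(tert-butyldimethylsilyloxy)methyl]-4-methoxy-6-(3-methylbut-2-enyloxy)phenoxy}-6-hydroxy-4-methylbenzoate
Conditions: K2CO3 (cat.), MeOH, 0 °C → rt
Reagents that add atoms: none
Why: Methanolysis of an aryl acetate (transesterification); exchange at the methyl ester is degenerate in methanol, and the alkyl silyl ether and the prenyl ether are stable to carbonate.

Step 12
Reactants: 21 methyl 2-{2-[(tert-butyldimethylsilyloxy)methyl]-4-methoxy-6-(3-methylbut-2-enyloxy)phenoxy}-6-hydroxy-4-methylbenzoate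
Product: 22 methyl 2-hydroxy-6-[2-(hydroxymethyl)-4-methoxy-6-(3-methylbut-2-enyloxy)phenoxy]-4-methylbenzoate
Conditions: TBAF, AcOH, THF, 0 °C → rt
Reagents that add atoms: none
Why: Fluoride cleavage of a primary silyl ether; the acetic acid buffer keeps the medium near neutral so that the liberated benzylic alkoxide does not lactonise onto the neighbouring ester, and it avoids the acid that would endanger the prenyl ether and the benzylic alcohol.

## Compound list

1 | 2-hydroxy-5-methoxybenzaldehyde | COc1ccc(O)c(C=O)c1 | starting material
2 | 3-bromo-2-hydroxy-5-methoxybenzaldehyde | COc1cc(Br)c(O)c(C=O)c1 | intermediate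
3 | 2,3-dihydroxy-5-methoxybenzaldehyde | COc1cc(O)c(O)c(C=O)c1 | intermediate
4 | 1-bromo-3-methylbut-2-ene (prenyl bromide) | CC(C)=CCBr | starting material
5 | 2-hydroxy-5-methoxy-3-(3-methylbut-2-enyloxy)benzaldehyde | COc1cc(OCC=C(C)C)c(O)c(C=O)c1 | intermediate
6 | 2-(hydroxymethyl)-4-methoxy-6-(3-methylbut-2-enyloxy)phenol | COc1cc(CO)c(O)c(OCC=C(C)C)c1 | intermediate
7 | 2-[(tert-butyldimethylsilyloxy)methyl]-4-methoxy-6-(3-methylbut-2-enyloxy)phenol | COc1cc(CO[Si](C)(C)C(C)(C)C)c(O)c(OCC=C(C)C)c1 | intermediate
8 | trichloroethylene | ClC=C(Cl)Cl | starting material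
9 | tert-butyl{[2-{[(E)-1,2-dichloroethenyl]oxy}-5-methoxy-3-(3-methylbut-2-enyloxy)phenyl]methoxy}dimethylsilane | Cl/C=C(Cl)\Oc1c(CO[Si](C)(C)C(C)(C)C)cc(OC)cc1OCC=C(C)C | intermediate
10 | tert-butyl{[2-(chloroethynyloxy)-5-methoxy-3-(3-methylbut-2-enyloxy)phenyl]methoxy}dimethylsilane (not isolated) | ClC#COc1c(CO[Si](C)(C)C(C)(C)C)cc(OC)cc1OCC=C(C)C | intermediate
11 | lithium acetylide of 12, {2-[2-[(tert-butyldimethylsilyloxy)methyl]-4-methoxy-6-(3-methylbut-2-enyloxy)phenoxy]ethynyl}lithium (not isolated) | [Li]C#COc1c(CO[Si](C)(C)C(C)(C)C)cc(OC)cc1OCC=C(C)C | intermediate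
12 | tert-butyl{[2-(ethynyloxy)-5-methoxy-3-(3-methylbut-2-enyloxy)phenyl]methoxy}dimethylsilane | C#COc1c(CO[Si](C)(C)C(C)(C)C)cc(OC)cc1OCC=C(C)C | intermediate
13 | dimethyl malonate | COC(=O)CC(=O)OC | starting material
14 | 2,2,6-trimethyl-4H-1,3-dioxin-4-one | CC1=CC(=O)OC(C)(C)O1 | starting material
15 | acetylketene (3-oxobut-1-en-1-one; not isolated) | CC(=O)C=C=O | intermediate
16 | dimethyl 2-(3-oxobutanoyl)malonate (formed as its sodium enolate; not isolated) | COC(=O)C(C(=O)OC)C(=O)CC(C)=O | intermediate
17 | methyl 4-hydroxy-6-methyl-2-oxo-2H-pyran-3-carboxylate | COC(=O)C1=C(O)C=C(C)OC1=O | intermediate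
18 | methyl 4-acetoxy-6-methyl-2-oxo-2H-pyran-3-carboxylate | COC(=O)C1=C(OC(C)=O)C=C(C)OC1=O | intermediate
19 | methyl 8-acetoxy-5-{2-[(tert-butyldimethylsilyloxy)methyl]-4-methoxy-6-(3-methylbut-2-enyloxy)phenoxy}-1-methyl-3-oxo-2-oxabicyclo[2.2.2]octa-5,7-diene-4-carboxylate (racemic; not isolated) | COC(=O)C12C(=O)OC(C)(C=C1OC(C)=O)C=C2Oc1c(CO[Si](C)(C)C(C)(C)C)cc(OC)cc1OCC=C(C)C | intermediate
20 | methyl 2-acetoxy-6-{2-[(tert-butyldimethylsilyloxy)methyl]-4-methoxy-6-(3-methylbut-2-enyloxy)phenoxy}-4-methylbenzoate | COC(=O)c1c(OC(C)=O)cc(C)cc1Oc1c(CO[Si](C)(C)C(C)(C)C)cc(OC)cc1OCC=C(C)C | intermediate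
21 | methyl 2-{2-[(tert-butyldimethylsilyloxy)methyl]-4-methoxy-6-(3-methylbut-2-enyloxy)phenoxy}-6-hydroxy-4-methylbenzoate | COC(=O)c1c(O)cc(C)cc1Oc1c(CO[Si](C)(C)C(C)(C)C)cc(OC)cc1OCC=C(C)C | intermediate
22 | methyl 2-hydroxy-6-[2-(hydroxymethyl)-4-methoxy-6-(3-methylbut-2-enyloxy)phenoxy]-4-methylbenzoate | COC(=O)c1c(O)cc(C)cc1Oc1c(CO)cc(OC)cc1OCC=C(C)C | target

## Step count and least certain steps

Total: 12 steps. Longest linear sequence: 10 steps (steps 1–7 and 10–12). The pyrone branch is 2 steps (8 and 9).

**Step 10 (key step).** The most likely failure is a cycloaddition that is too slow. The 6-methyl group hinders and deactivates the pyrone terminus, and an aryloxy alkyne is a weaker donor than a ketene acetal. Thermal oligomerisation of 12, or a stepwise attack at the acetoxy-bearing C4 with loss of acetate, could then outrun the [4+2], and the regiochemistry could leak.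

The fallback uses known chemistry and sets out from phenol 7. Commercial 2,6-dihydroxy-4-methylbenzoic acid F1 would be converted with acetone and trifluoroacetic anhydride into 5-hydroxy-2,2,7-trimethyl-4H-1,3-benzodioxin-4-one F2. Triflation would give 2,2,7-trimethyl-4-oxo-4H-1,3-benzodioxin-5-yl trifluoromethanesulfonate F3. Palladium-catalysed diaryl ether coupling of F3 with 7 (bulky biarylphosphine ligand, K3PO4, toluene) would give 5-{2-[(tert-butyldimethylsilyloxy)methyl]-4-methoxy-6-(3-methylbut-2-enyloxy)phenoxy}-2,2,7-trimethyl-4H-1,3-benzodioxin-4-one F4. Opening of the dioxinone with sodium methoxide in methanol would give the methyl ester and the free phenol, which is 21, where the route is rejoined. The bulk of the ligand should keep palladium off the prenyl ether.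

**Step 7.** The most likely failure is loss of the terminal ynol ether after it has formed, by acid-catalysed hydration to an aryl acetate or by oligomerisation on concentration or on silica. A second risk is competing metalation if the temperature rises.

The fallback changes the form in which the alkyne is isolated. Starting from 9, the lithium acetylide 11 would be quenched with chlorotrimethylsilane instead of methanol. This gives the C-silylated tert-butyl{[5-methoxy-3-(3-methylbut-2-enyloxy)-2-{[2-(trimethylsilyl)ethynyl]oxy}phenyl]methoxy}dimethylsilane F5, which should survive chromatography and storage. The alkynyl–silicon bond would be cleaved with catalytic K2CO3 in methanol just before use. The crude solution of 12 would then go into step 10 after solvent exchange, so the route is rejoined at 12.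

**Step 8.** The most likely failure is that the sodium malonate, poorly soluble in hot toluene, does not trap 15 efficiently. Dimerisation of 15 to dehydroacetic acid would then dominate, or the ring closure of 16 would stall.

The fallback replaces thermal ketene generation by direct acylation. Starting from 13, its sodium enolate would be treated at 0 °C with diketene (4-methyleneoxetan-2-one) F6, which is opened at its lactone carbonyl without heating. This gives the same tricarbonyl compound 16, and acidification and gentle warming would close it to 17, where the route is rejoined.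

**Step 3.** The most likely failure is incomplete formation of the dianion. Alkylation would then occur on the 2-oxygen or on both oxygens, with some C-prenylation.

The fallback removes the competition by tying up the 2-oxygen. Starting from 3, borohydride reduction would give 3-(hydroxymethyl)-5-methoxybenzene-1,2-diol F7. 2,2-Dimethoxypropane with catalytic acid would close the six-membered acetonide between the benzylic and the neighbouring phenolic oxygen, giving 6-methoxy-2,2-dimethyl-4H-1,3-benzodioxin-8-ol F8. The one remaining phenol would be alkylated with 4 and K2CO3 to give 6-methoxy-2,2-dimethyl-8-(3-methylbut-2-enyloxy)-4H-1,3-benzodioxine F9. Mild aqueous acetic acid would remove the acetonide and give 6, where the route is rejoined, two steps longer.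

## Further compounds

F1 | step 10 | 2,6-dihydroxy-4-methylbenzoic acid | Cc1cc(O)c(C(=O)O)c(O)c1
F2 | step 10 | 5-hydroxy-2,2,7-trimethyl-4H-1,3-benzodioxin-4-one | Cc1cc(O)c2C(=O)OC(C)(C)Oc2c1
F3 | step 10 | 2,2,7-trimethyl-4-oxo-4H-1,3-benzodioxin-5-yl trifluoromethanesulfonate | Cc1cc(OS(=O)(=O)C(F)(F)F)c2C(=O)OC(C)(C)Oc2c1
F4 | step 10 | 5-{2-[(tert-butyldimethylsilyloxy)methyl]-4-methoxy-6-(3-methylbut-2-enyloxy)phenoxy}-2,2,7-trimethyl-4H-1,3-benzodioxin-4-one | CC1(C)OC(=O)c2c(O1)cc(C)cc2Oc1c(CO[Si](C)(C)C(C)(C)C)cc(OC)cc1OCC=C(C)C
F5 | step 7 | tert-butyl{[5-methoxy-3-(3-methylbut-2-enyloxy)-2-{[2-(trimethylsilyl)ethynyl]oxy}phenyl]methoxy}dimethylsilane | C[Si](C)(C)C#COc1c(CO[Si](C)(C)C(C)(C)C)cc(OC)cc1OCC=C(C)C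
F6 | step 8 | diketene (4-methyleneoxetan-2-one) | C=C1CC(=O)O1
F7 | step 3 | 3-(hydroxymethyl)-5-methoxybenzene-1,2-diol | COc1cc(O)c(O)c(CO)c1
F8 | step 3 | 6-methoxy-2,2-dimethyl-4H-1,3-benzodioxin-8-ol | COc1cc(O)c2OC(C)(C)OCc2c1
F9 | step 3 | 6-methoxy-2,2-dimethyl-8-(3-methylbut-2-enyloxy)-4H-1,3-benzodioxine | COc1cc(OCC=C(C)C)c2OC(C)(C)OCc2c1
A1 | alternative 1 | 5-{2-[(tert-butyldimethylsilyloxy)methyl]-6-hydroxy-4-methoxyphenoxy}-2,2,7-trimethyl-4H-1,3-benzodioxin-4-one | CC1(C)OC(=O)c2c(O1)cc(C)cc2Oc1c(CO[Si](C)(C)C(C)(C)C)cc(OC)cc1O
A2 | alternative 1 | 5-{[4,4-dimethoxy-2-(trimethylsilyloxy)buta-1,3-dien-1-yl]oxy}-2,2,7-trimethyl-4H-1,3-benzodioxin-4-one | CC1(C)OC(=O)c2c(O1)cc(C)cc2OC=C(O[Si](C)(C)C)C=C(OC)OC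
A3 | alternative 1 | tert-butyldimethyl{[(2E)-3-nitroprop-2-en-1-yl]oxy}silane | CC(C)(C)[Si](C)(C)OC/C=C/[N+](=O)[O-]
A4 | alternative 2 | 2-[2-(1,3-dioxolan-2-yl)-4-methoxy-6-(3-methylbut-2-enyloxy)phenoxy]-6-(methoxymethoxy)-4-methylbenzoic acid | COCOc1cc(C)cc(Oc2c(OCC=C(C)C)cc(OC)cc2C3OCCO3)c1C(=O)O
A5 | alternative 2 | 2-(1,3-dioxolan-2-yl)-4-methoxy-6-(3-methylbut-2-enyloxy)phenol | Oc1c(C2OCCO2)cc(OC)cc1OCC=C(C)C
A6 | alternative 2 | 3-(methoxymethoxy)-5-methyl-2-(trimethylsilyl)phenyl trifluoromethanesulfonate | COCOc1cc(C)cc(OS(=O)(=O)C(F)(F)F)c1[Si](C)(C)C
A7 | alternative 2 | carbon dioxide | O=C=O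
A8 | alternative 3 | methyl 2-{2-[(tert-butyldimethylsilyloxy)methyl]-4-methoxy-6-(3-methylbut-2-enyloxy)phenoxy}-6-hydroxy-4-methylbenzoate | COC(=O)c1c(O)cc(C)cc1Oc1c(CO[Si](C)(C)C(C)(C)C)cc(OC)cc1OCC=C(C)C
A9 | alternative 3 | [(1-methoxy-3-methylbuta-1,3-dien-1-yl)oxy]trimethylsilane | COC(O[Si](C)(C)C)=CC(C)=C
A10 | alternative 3 | methyl 3-{2-[(tert-butyldimethylsilyloxy)methyl]-4-methoxy-6-(3-methylbut-2-enyloxy)phenoxy}prop-2-ynoate | COC(=O)C#COc1c(CO[Si](C)(C)C(C)(C)C)cc(OC)cc1OCC=C(C)C
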